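Remark: atoms are numbered as in germacranolides (C1 ketone, C2=C3 enol ether, C4 with methyl C15, C5 carbinol, C6 lactone oxygen, C7, C8 angelate, C9 carbinol, C10 with methyl C14 and the ether oxygen, C11 with OH and C13H2Cl, C12 lactone carbonyl). Aldehyde 3 is taken as a purchasable compound and is distilled before use.

## Analysis of the target

Target 25 is a ten-membered carbocycle C1–C10 bridged by an oxygen between C3 and C10. O, C3, C2, C1 and C10 form a 3(2H)-furanone (ring A), the large ring is in effect a nine-membered cyclic ether (ring B), and a γ-lactone (ring C: C6, C7, C11, C12, O) is trans-fused at C6–C7. It has eight stereocentres (4R,5S,6S,7S,8S,9S,10S,11S), seven of them contiguous along ring B. The C7–C11, C8–O, C9–O and C10–O bonds lie on one face and the C6–O bond on the other; C5–OH/C6–O are threo and C4–CH3/C5–OH are anti. The sensitive groups are: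
- the angelate at C8, which isomerises Z to E under nucleophilic catalysis;
- the C11/C13 chlorohydrin, which closes to the epoxide with base;
- the C9 hydroxyl, β to the C1 ketone, which can be lost by retro-aldol cleavage because C10 would leave as an aromatic furan-3-olate;
- the C5 oxygen, β to the vinylogously acidic C4–H.

The difficulty is a strained medium ring that carries seven adjacent heteroatom-bearing carbons and three secondary oxygens that must end up differentiated (C5–OH, C8–O-acyl, C9–OH). The feature on which the route is built is the C7–C8 bond. C7 (bearing C11) and C8 (bearing oxygen) have the syn relationship that 2-(alkoxycarbonyl)allyl metals give with aldehydes. The C6/C7 relationship of the trans lactone is the one such reagents disfavour. Ring A is a rigid turn that brings the C3 and C10 side chains together.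

## Retrosynthetic reasoning

25 to 23 and 22. The C13–Cl and C11–OH bonds are cut last: the chlorohydrin is the chloride-opened form of spiro-epoxide 23, which comes from the α-methylene lactone 22. On the rigid trans-fused lactone the peroxide enolate closes on the face of H7, so C11 is set by the ring. Only the unhindered exocyclic alkene is a good acceptor, so the angelate can already be in place.

22 to 21. The lactone C12–O6 bond is cut. In 21 the C5/C6 diol is an acetonide and C12 is a tert-butyl ester, so one acid treatment must unmask both and close the five-membered lactone on O6. The gain is that O5 and O6 need no individual protecting groups and that C12 cannot lactonise onto O8 earlier.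

21 to 19 and 20. The ester C–O bond at C8 is cut. In 19 the C8 hydroxyl is the only free hydroxyl, so acylation with 20 needs no selectivity among the three secondary oxygens.

19 to 18 (key disconnection). The C7–C8 bond of ring B is cut, giving an open chain held together only by ring A: allylic bromide at C13, aldehyde at C8. The usual cut of a germacranolide is C6–C7 with lactonisation. It is not used here because that closure must create the C6/C7 anti relationship and a C5/C6 syn relationship next to a protected α-oxygen, both against the normal sense of the reaction. At C7–C8 the normal sense (syn adduct from a Z reagent, Felkin–Anh addition to the α-silyloxy aldehyde) is the one the target has, and the new C8 hydroxyl is born free for the angelate. The forward reaction has to close the medium ring and set C7 and C8 together.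

18 to 13 and 14. The C7–C11 bond is cut: a Morita–Baylis–Hillman reaction of aldehyde 13 with 14, then allylic bromination with transposition, gives the Z allylic bromide. The C8 aldehyde comes from cleaving a terminal 1,2-diol (16), which removes a carbon that is only needed earlier as a stereochemical control element. 13 comes from 12 by oxidation, and 12 from 11 by moving the acetonide from O6/O7 to O5/O6.

11 to 4 and 9. Ring A is cut at O–C3 and at C1–C2: an acetylide from 4 adds to the lactone carbonyl of 9, and the tertiary C10 hydroxyl closes onto the resulting ynone (10). The lactone stops the addition at the ketone stage, and only the oxygen that must become the ring oxygen is free. C4, C5, C6, C9 and C10 arrive with the two fragments.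

9 to 3 and 5; 4 to 2 and 3; 2 to 1. Lactone 9 comes from butenolide 7 by a dihydroxylation steered by the C8 stereocentre (8), and 7 from aldehyde 3 and phosphonate 5 through Z-enoate 6. Alkyne 4 comes from the same aldehyde 3 and mesylate 2 (from 1) by a propargylation that sets C4 and C5. Both halves thus start from one chiral aldehyde.

## Alternatives that were turned down

Alternative 1: the textbook cut, C6–C7 with lactonisation. The forward key step is an intramolecular Barbier or chromium-mediated allylation of the C6 aldehyde by the C13 bromide of A1, followed by closure of the lactone in the same pot. It closes two rings at once. It was turned down for three reasons: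
- The Z reagent adds through a chair transition state to give the syn adduct, which is the cis-fused lactone.
- The α-silyloxy aldehyde prefers the 5,6-anti product, while the target needs 5,6-syn.
- The C8 oxygen must be an ether during the step (an ester there invites 1,4-elimination of the allyl metal), so two extra protecting-group steps are needed for the angelate.

Both stereocentres would therefore have to form against the local preference.

Alternative 2: ring expansion. The C3–C4 bond is formed and C1–C6 broken by an anionic oxy-Cope rearrangement of the 1-(ethoxyethynyl)-2-propenylcyclohexanol A2, whose six-membered ring holds C1 and C6–C10. The resulting ten-membered vinylogous ester would then close ring A transannularly. It changes the connectivity and sets C4, but it was turned down: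
- A2 needs a fully substituted cyclohexane with the all-cis C7–C10 array, which reagent approach on such rings disfavours.
- The isopropenyl methyl must later be oxidised to C12.
- The C5/C6 diol would have to be set on a flexible trans-cycloalkene.
- The rearrangement of an ynol ether alkoxide lacks close precedent.

The risk would be spread over many steps.

Alternative 3: macrocycle first, then transannular closure of ring A. The cyclodec-2-ynone A3 would be closed at C1–C2 by an intramolecular alkynylation, and the C10 hydroxyl would then add across the ring to C3 (5-endo-dig). The key step creates no stereocentre. It was turned down because A3 is a strained cycloalkyne fused to a trans lactone, and because all seven ring stereocentres and the lactone would have to be assembled on an open chain first. That costs more steps than the closure saves.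

Key step: step 13

## Route

Step 1
Reactants: 1 (R)-but-3-yn-2-ol
Product: 2 (R)-but-3-yn-2-yl methanesulfonate
Conditions: MsCl, Et3N, CH2Cl2, −78 → 0 °C
Reagents that add atoms: methanesulfonyl chloride, CS(=O)(=O)Cl
Why: Sulfonylation of a secondary propargylic alcohol; the stereocentre is untouched and becomes the leaving-group carbon for step 2.

Step 2
Reactants: 2 (R)-but-3-yn-2-yl methanesulfonate; 3 (S)-2,2-dimethyl-1,3-dioxolane-4-carbaldehyde
Product: 4 (1S,2S)-1-[(4S)-2,2-dimethyl-1,3-dioxolan-4-yl]-2-methylbut-3-yn-1-ol
Conditions: Pd(OAc)2 (5 mol %), PPh3 (5 mol %), Et2Zn (3 equiv), THF, −78 → −20 °C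
Reagents that add atoms: none
Why: Palladium-catalysed propargylation through a chiral allenylzinc: zerovalent palladium displaces the mesylate anti (SN2′), transmetalation gives the allenylzinc, and this adds to 3 through a cyclic SE2′ transition state. The C4-methyl/C5-hydroxyl anti relationship comes from that transition state and the absolute sense from the (R)-mesylate (the new C–C bond forms opposite to the C–O bond of 2), so the reagent is expected to fix C5 and give the 5,6-syn pattern.

Step 3
Reactants: 3 (S)-2,2-dimethyl-1,3-dioxolane-4-carbaldehyde; 5 ethyl 2-(diphenoxyphosphoryl)propanoate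
Product: 6 ethyl (Z)-3-[(4R)-2,2-dimethyl-1,3-dioxolan-4-yl]-2-methylprop-2-enoate
Conditions: NaH, THF, −78 → 0 °C
Reagents that add atoms: none
Why: Z-selective Horner–Wadsworth–Emmons reaction (diaryl phosphonate variant); the Z geometry puts the ester cis to C8 for lactonisation, and the α-alkoxy aldehyde does not epimerise at low temperature.

Step 4
Reactants: 6 ethyl (Z)-3-[(4R)-2,2-dimethyl-1,3-dioxolan-4-yl]-2-methylprop-2-enoate
Product: 7 (R)-5-(hydroxymethyl)-3-methylfuran-2(5H)-one
Conditions: aq. HCl (1 M), THF, 25 °C
Reagents that add atoms: none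
Why: Acetal hydrolysis frees the diol, and the γ-hydroxyl of the Z-enoate lactonises spontaneously to the butenolide (five-membered ring preferred over the six-membered alternative).

Step 5
Reactants: 7 (R)-5-(hydroxymethyl)-3-methylfuran-2(5H)-one
Product: 8 (3S,4S,5S)-3,4-dihydroxy-5-(hydroxymethyl)-3-methyloxolan-2-one
Conditions: OsO4 (2 mol %), NMO, acetone/H2O, 25 °C
Reagents that add atoms: N-methylmorpholine N-oxide, C[N+]1([O-])CCOCC1; water, O
Why: Catalytic syn-dihydroxylation of the butenolide on the face opposite the C8 hydroxymethyl group sets C9 and C10 together as the cis-diol (ribo pattern), with the tertiary C10 carbinol.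

Step 6
Reactants: 8 (3S,4S,5S)-3,4-dihydroxy-5-(hydroxymethyl)-3-methyloxolan-2-one
Product: 9 (3S,4S,5S)-4-[(tert-butyldimethylsilyl)oxy]-5-{[(tert-butyldimethylsilyl)oxy]methyl}-3-hydroxy-3-methyloxolan-2-one
Conditions: TBSCl (2.3 equiv), imidazole, DMF, 0 → 25 °C
Reagents that add atoms: tert-butyldimethylsilyl chloride, CC(C)(C)[Si](C)(C)Cl
Why: Silylation of the primary and the secondary hydroxyl; the tertiary α-hydroxyl is too hindered to react and stays free as the future furanone oxygen.

Step 7
Reactants: 4 (1S,2S)-1-[(4S)-2,2-dimethyl-1,3-dioxolan-4-yl]-2-methylbut-3-yn-1-ol; 9 bis-silylated lactone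
Product: 11 3(2H)-furanone with free C5 and C8 hydroxyls (C3 side chain: C4 methyl, C5–OH, terminal O6/O7 acetonide; C10 side chain: C9–OTBS, C8–OH, CH2OTBS), via hydroxy ynone 10 (not isolated)
Conditions: 4, n-BuLi (2.1 equiv), THF, −78 °C; 9 pre-treated with LiN(SiMe3)2 (1.0 equiv), −78 → −40 °C; AcOH; then Et2NH, EtOH, 25 °C
Reagents that add atoms: none
Why: The lithium acetylide adds to the lactone carbonyl to give a tetrahedral intermediate that does not over-add and opens on protonation to α′-hydroxy ynone 10. Diethylamine then mediates conjugate addition–elimination of the tertiary C10 hydroxyl (net 5-endo-dig) to the 3(2H)-furanone. The C9 silyl ether blocks the competing six-membered closure, the C5 hydroxyl cannot reach C3, and no stereocentre is touched.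

Step 8
Reactants: 11 furanone with terminal acetonide
Product: 12 furanone with O5/O6 trans-acetonide and free C7 (primary) and C8 (secondary) hydroxyls
Conditions: camphorsulfonic acid (10 mol %), acetone, 25 °C
Reagents that add atoms: none
Why: Acid-catalysed acetal migration under thermodynamic control: the threo 5,6-diol forms a trans-4,5-disubstituted dioxolane that is favoured over the terminal one, which frees the primary C7 hydroxyl.

Step 9
Reactants: 12 furanone diol with O5/O6 acetonide
Product: 13 C7 aldehyde (O5/O6 acetonide, C8–OH free)
Conditions: TEMPO (10 mol %), PhI(OAc)2, CH2Cl2, 25 °C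
Reagents that add atoms: none
Why: Oxoammonium oxidation is selective for the primary alcohol over the hindered secondary C8 hydroxyl; the trans-dioxolane aldehyde is already the more stable epimer at C6.

Step 10
Reactants: 13 C7 aldehyde; 14 tert-butyl acrylate
Product: 15 Morita–Baylis–Hillman adduct (C7 carbinol as a mixture of epimers, C11=C13 methylene, C12 tert-butyl ester)
Conditions: DABCO (1 equiv), 14 (excess), MeOH (3 equiv), 25 °C
Reagents that add atoms: none
Why: Morita–Baylis–Hillman reaction of an activated α-alkoxy aldehyde forms C7–C11; the C7 carbinol configuration is irrelevant because it is removed in step 12.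

Step 11
Reactants: 15 Morita–Baylis–Hillman adduct
Product: 17 C8 aldehyde (α-silyloxy aldehyde, C7 allylic alcohol retained), via triol 16 (not isolated)
Conditions: HF·pyridine, pyridine, THF, 0 °C; then NaIO4, THF/pH 7 buffer, 0 → 25 °C
Reagents that add atoms: none
Why: Buffered fluoride cleaves the primary silyl ether selectively over the hindered secondary one. Periodate then cleaves the only 1,2-diol, which removes the carbon that steered step 5 and leaves C8 as the aldehyde.

Step 12
Reactants: 17 C8 aldehyde with C7 allylic alcohol
Product: 18 (Z)-allylic bromide (C13H2Br, C11=C7, C8 aldehyde)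
Conditions: NBS, Me2S (pre-mixed), CH2Cl2, −20 → 0 °C
Reagents that add atoms: N-bromosuccinimide, O=C1CCC(=O)N1Br
Why: Corey–Kim-type activation of the allylic alcohol and SN2′ attack of bromide give the rearranged primary bromide with the more stable Z geometry (C6 cis to CH2Br); the aldehyde and silyl ether are inert to the sulfonium reagent.

Step 13
Reactants: 18 (Z)-allylic bromide with C8 aldehyde
Product: 19 ten-membered carbocycle (C8–OH free, C7 bearing the tert-butyl acrylate unit, O5/O6 acetonide, C9–OTBS)
Conditions: CrCl2 (8 equiv), THF, 25 °C, slow addition of 18 (final 2 mM)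
Reagents that add atoms: none
Why: Two equivalents of CrCl2 reduce the C13–Br bond to an allyl chromium dichloride (trivalent chromium), which adds through its γ-carbon C7 to the C8 aldehyde in a closed six-membered chair transition state, moving the double bond to C11=C13. The closest known reaction type is the Nozaki–Hiyama–Kishi/Barbier-type macrocyclisation of ω-formyl 2-(bromomethyl)alk-2-enoates used to close ten-membered germacranolide rings. One ring is closed, the ten-membered carbocycle (ring B, a nine-membered ether when counted through the furanone oxygen), by a 10-exo-trig attack on the carbonyl; ring A and the trans-dioxolane act as rigid turns that hold C7 and C8 within reach. For the C7/C8 relationship, the Z geometry of C11=C7 places C6 axial in the chair while C9 sits equatorial, which gives the syn arrangement of C8–O and C7–C6 found in the target. For C8, the C9–OSi bond stands antiperiplanar to the incoming carbon (Felkin–Anh arrangement), which gives the 8,9-anti pattern. For C7, A(1,3) strain between C6 and C13H2 puts H6 in the alkene plane and the aldehyde should enter anti to the C6–O bond, the sense required for the later trans lactone, so the three elements reinforce one another. The step needs addition to the aldehyde only (ester and furanone carbonyl are inert to allyl chromium reagents), cyclisation over oligomerisation (high dilution) and no lactonisation of the new C8 alkoxide, which the tert-butyl ester secures.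

Step 14
Reactants: 19 ten-membered C8 alcohol; 20 angelic acid ((Z)-2-methylbut-2-enoic acid)
Product: 21 C8 angelate (tert-butyl ester, O5/O6 acetonide, C9–OTBS)
Conditions: 20, 2,4,6-trichlorobenzoyl chloride, Et3N, toluene, 25 °C; then 19, toluene, 75 °C
Reagents that add atoms: none
Why: Yamaguchi-type mixed-anhydride acylation of the only free hydroxyl; leaving out a nucleophilic catalyst limits Z-to-E isomerisation of the angelate, and C8 keeps its configuration.

Step 15
Reactants: 21 C8 angelate
Product: 22 α-methylene γ-lactone (O6–C12 lactone, C5–OH free, C8 angelate, C9–OTBS)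
Conditions: CF3CO2H/CH2Cl2/H2O (20:78:2), 0 → 25 °C
Reagents that add atoms: none
Why: Acid removes the acetonide and the tert-butyl ester, and the γ-hydroxy acid closes on O6 (five-membered ring preferred over the six-membered ring through O5). C6 and C7 are already set, so the trans ring fusion follows.

Step 16
Reactants: 22 α-methylene γ-lactone
Product: 23 11,13-spiro-epoxide
Conditions: t-BuOOH (in decane), DBU, CH2Cl2, 0 °C
Reagents that add atoms: tert-butyl hydroperoxide, CC(C)(C)OO
Why: Weitz–Scheffer nucleophilic epoxidation: the peroxide anion adds to the unhindered exocyclic CH2 much faster than to the β-substituted angelate or the vinylogous ester of ring A. The lactone enolate closes the epoxide on the face of H7, away from C8, which sets C11; the C9 silyl ether prevents retro-aldol cleavage under the base.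

Step 17
Reactants: 23 11,13-spiro-epoxide
Product: 25 target CNP0340393.2, via chlorohydrin silyl ether 24 (not isolated)
Conditions: HCl (4 M in dioxane), CH2Cl2, −20 → 0 °C; evaporate; then aq. HF (48%), MeCN, 0 → 25 °C
Reagents that add atoms: hydrogen chloride, Cl
Why: Chloride opens the protonated epoxide by SN2 at primary C13 (a cation at C11 is disfavoured next to the carbonyl), so C11 keeps its oxygen and configuration. Aqueous HF then cleaves the hindered C9 silyl ether under acidic conditions, which avoid base-induced epoxide re-closure and retro-aldol cleavage.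

## Compound list

1 | (R)-but-3-yn-2-ol | O[C@H](C)C#C | starting material
2 | (R)-but-3-yn-2-yl methanesulfonate | CS(=O)(=O)O[C@H](C)C#C | intermediate
3 | (S)-2,2-dimethyl-1,3-dioxolane-4-carbaldehyde | O=C[C@@H]1COC(C)(C)O1 | starting material
4 | (1S,2S)-1-[(4S)-2,2-dimethyl-1,3-dioxolan-4-yl]-2-methylbut-3-yn-1-ol | C#C[C@H](C)[C@H](O)[C@@H]1COC(C)(C)O1 | intermediate
5 | ethyl 2-(diphenoxyphosphoryl)propanoate | CCOC(=O)C(C)P(=O)(Oc1ccccc1)Oc1ccccc1 | starting material
6 | ethyl (Z)-3-[(4R)-2,2-dimethyl-1,3-dioxolan-4-yl]-2-methylprop-2-enoate | CCOC(=O)/C(C)=C\[C@@H]1COC(C)(C)O1 | intermediate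
7 | (R)-5-(hydroxymethyl)-3-methylfuran-2(5H)-one | CC1=C[C@H](CO)OC1=O | intermediate
8 | (3S,4S,5S)-3,4-dihydroxy-5-(hydroxymethyl)-3-methyloxolan-2-one | O=C1O[C@@H](CO)[C@H](O)[C@]1(C)O | intermediate
9 | (3S,4S,5S)-4-[(tert-butyldimethylsilyl)oxy]-5-{[(tert-butyldimethylsilyl)oxy]methyl}-3-hydroxy-3-methyloxolan-2-one | O=C1O[C@@H](CO[Si](C)(C)C(C)(C)C)[C@H](O[Si](C)(C)C(C)(C)C)[C@]1(C)O | intermediate
10 | open-chain α′-hydroxy ynone (C1 ketone, C2≡C3; C10–OH, C9–OTBS, C8–OH, CH2OTBS; C4 methyl, C5–OH, O6/O7 acetonide) | CC1(C)OC[C@H](O1)[C@@H](O)[C@@H](C)C#CC(=O)[C@@](C)(O)[C@@H](O[Si](C)(C)C(C)(C)C)[C@@H](O)CO[Si](C)(C)C(C)(C)C | intermediate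
11 | 3(2H)-furanone with C5–OH and C8–OH free, terminal O6/O7 acetonide, C9–OTBS and CH2OTBS | CC1(C)OC[C@H](O1)[C@@H](O)[C@@H](C)C1=CC(=O)[C@@](C)(O1)[C@@H](O[Si](C)(C)C(C)(C)C)[C@@H](O)CO[Si](C)(C)C(C)(C)C | intermediate
12 | 3(2H)-furanone with O5/O6 trans-acetonide, C7–OH and C8–OH free | OC[C@@H]1OC(C)(C)O[C@H]1[C@@H](C)C1=CC(=O)[C@@](C)(O1)[C@@H](O[Si](C)(C)C(C)(C)C)[C@@H](O)CO[Si](C)(C)C(C)(C)C | intermediate
13 | C7 aldehyde of 12 | O=C[C@@H]1OC(C)(C)O[C@H]1[C@@H](C)C1=CC(=O)[C@@](C)(O1)[C@@H](O[Si](C)(C)C(C)(C)C)[C@@H](O)CO[Si](C)(C)C(C)(C)C | intermediate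
14 | tert-butyl acrylate | C=CC(=O)OC(C)(C)C | starting material
15 | Morita–Baylis–Hillman adduct (C7 carbinol epimers, tert-butyl 2-methylene ester) | C=C(C(=O)OC(C)(C)C)C(O)[C@@H]1OC(C)(C)O[C@H]1[C@@H](C)C1=CC(=O)[C@@](C)(O1)[C@@H](O[Si](C)(C)C(C)(C)C)[C@@H](O)CO[Si](C)(C)C(C)(C)C | intermediate
16 | triol after loss of the primary silyl group | C=C(C(=O)OC(C)(C)C)C(O)[C@@H]1OC(C)(C)O[C@H]1[C@@H](C)C1=CC(=O)[C@@](C)(O1)[C@@H](O[Si](C)(C)C(C)(C)C)[C@@H](O)CO | intermediate
17 | C8 aldehyde with C7 allylic alcohol | C=C(C(=O)OC(C)(C)C)C(O)[C@@H]1OC(C)(C)O[C@H]1[C@@H](C)C1=CC(=O)[C@@](C)(O1)[C@@H](O[Si](C)(C)C(C)(C)C)C=O | intermediate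
18 | (Z)-allylic bromide with C8 aldehyde | BrC/C(C(=O)OC(C)(C)C)=C\[C@@H]1OC(C)(C)O[C@H]1[C@@H](C)C1=CC(=O)[C@@](C)(O1)[C@@H](O[Si](C)(C)C(C)(C)C)C=O | intermediate
19 | ten-membered carbocycle with C8–OH, C7 tert-butyl acrylate unit, O5/O6 acetonide, C9–OTBS | O[C@H]1[C@@H](C(=C)C(=O)OC(C)(C)C)[C@@H]2OC(C)(C)O[C@H]2[C@@H](C)C2=CC(=O)[C@@](C)(O2)[C@H]1O[Si](C)(C)C(C)(C)C | intermediate
20 | angelic acid ((Z)-2-methylbut-2-enoic acid) | C/C=C(/C)C(=O)O | starting material
21 | C8 angelate of 19 | C/C=C(/C)C(=O)O[C@H]1[C@@H](C(=C)C(=O)OC(C)(C)C)[C@@H]2OC(C)(C)O[C@H]2[C@@H](C)C2=CC(=O)[C@@](C)(O2)[C@H]1O[Si](C)(C)C(C)(C)C | intermediate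
22 | α-methylene γ-lactone (C5–OH free, C8 angelate, C9–OTBS) | C/C=C(/C)C(=O)O[C@H]1[C@@H]2[C@H](OC(=O)C2=C)[C@@H](O)[C@@H](C)C2=CC(=O)[C@@](C)(O2)[C@H]1O[Si](C)(C)C(C)(C)C | intermediate
23 | 11,13-spiro-epoxide of 22 | C/C=C(/C)C(=O)O[C@H]1[C@@H]2[C@H](OC(=O)[C@]23CO3)[C@@H](O)[C@@H](C)C2=CC(=O)[C@@](C)(O2)[C@H]1O[Si](C)(C)C(C)(C)C | intermediate
24 | chlorohydrin, C9 silyl ether | C/C=C(/C)C(=O)O[C@H]1[C@@H]2[C@H](OC(=O)[C@]2(O)CCl)[C@@H](O)[C@@H](C)C2=CC(=O)[C@@](C)(O2)[C@H]1O[Si](C)(C)C(C)(C)C | intermediate
25 | CNP0340393.2 (4R,5S,6S,7S,8S,9S,10S,11S) | C/C=C(/C)C(=O)O[C@H]1[C@@H]2[C@H](OC(=O)[C@]2(O)CCl)[C@@H](O)[C@@H](C)C2=CC(=O)[C@@](C)(O2)[C@H]1O | target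

## Step count and least certain steps

Total step count: 17. Longest linear sequence: 15 steps (steps 3 to 17, from 3 and 5); the other branch (steps 1, 2, then 7 to 17) has 13.

Step 13 (key step). The most likely failure is ring closure through the wrong aldehyde face: the strain of the nine-membered ether ring can override the Felkin–Anh preference and give the C8 epimer. Intermolecular allylation can also outrun cyclisation. The C6-to-C7 induction rests on a model, not on a rigid ring. Fallback, from 18 back to 21: if the same chromium-mediated closure of 18 gives mainly the 8-epimeric alcohol F1, that alcohol is esterified with 20 under Mitsunobu conditions (PPh3, DIAD, toluene). This inverts C8 and installs the angelate in one operation, so the route rejoins at 21 and step 14 is not needed.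

Step 2. The aldehyde 3 itself prefers Felkin–Anh attack (5,6-anti), while the route needs the 5,6-syn product, so the pairing is mismatched and reagent control may erode. Fallback, from 3 back to 4: asymmetric crotylboration of 3 with the antipode of (E)-crotyldiisopinocampheylborane that delivers the (1S) carbinol gives homoallylic alcohol F2. Silylation (Et3SiOTf, 2,6-lutidine) gives silyl ether F3, ozonolysis (O3, then PPh3) gives aldehyde F4, Ohira–Bestmann alkynylation (dimethyl (1-diazo-2-oxopropyl)phosphonate, K2CO3, MeOH) gives silylated alkyne F5, and PPTS in MeOH removes the silyl group to give 4.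

Step 7. Addition of the acetylide to the hindered carbonyl of 9, which sits next to a tertiary alkoxide, may stall, and alkoxide-induced opening of the lactone may compete. Fallback, from 9 and 4 back to 11: 9 is reduced with i-Bu2AlH at −78 °C to lactol F6, whose aldehyde form is more electrophilic. Dilithiated 4 adds to it to give propargylic alcohol F7. MnO2 oxidises only the propargylic hydroxyl to give ynone 10, which is closed to 11 with Et2NH as in step 7.

Step 15. The acid strong enough to cleave the tert-butyl ester may also remove the C9 silyl ether, which would expose the retro-aldol-prone hydroxyl before the basic epoxidation. Fallback, from 21 back to 22: the acetonide alone is removed with 80% aqueous AcOH at 40 °C to give dihydroxy tert-butyl ester F8. Its C6 hydroxyl is then lactonised by mild acid-catalysed transesterification (PPTS, toluene, 70 °C) with loss of tert-butanol, giving 22 without strong acid.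

## Further compounds

F1 | step 13 | C8 epimer of alcohol 19 | O[C@@H]1[C@@H](C(=C)C(=O)OC(C)(C)C)[C@@H]2OC(C)(C)O[C@H]2[C@@H](C)C2=CC(=O)[C@@](C)(O2)[C@H]1O[Si](C)(C)C(C)(C)C
F2 | step 2 | homoallylic alcohol (vinyl analogue of 4) | C=C[C@H](C)[C@H](O)[C@@H]1COC(C)(C)O1
F3 | step 2 | triethylsilyl ether of F2 | C=C[C@H](C)[C@H](O[Si](CC)(CC)CC)[C@@H]1COC(C)(C)O1
F4 | step 2 | α-methyl aldehyde from ozonolysis of F3 | O=C[C@H](C)[C@H](O[Si](CC)(CC)CC)[C@@H]1COC(C)(C)O1
F5 | step 2 | triethylsilyl ether of 4 | C#C[C@H](C)[C@H](O[Si](CC)(CC)CC)[C@@H]1COC(C)(C)O1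
F6 | step 7 | lactol from reduction of 9 (anomers) | OC1O[C@@H](CO[Si](C)(C)C(C)(C)C)[C@H](O[Si](C)(C)C(C)(C)C)[C@]1(C)O
F7 | step 7 | propargylic alcohol (C1 carbinol epimers) | CC1(C)OC[C@H](O1)[C@@H](O)[C@@H](C)C#CC(O)[C@@](C)(O)[C@@H](O[Si](C)(C)C(C)(C)C)[C@@H](O)CO[Si](C)(C)C(C)(C)C
F8 | step 15 | 5,6-dihydroxy tert-butyl ester from 21 | C/C=C(/C)C(=O)O[C@H]1[C@@H](C(=C)C(=O)OC(C)(C)C)[C@H](O)[C@@H](O)[C@@H](C)C2=CC(=O)[C@@](C)(O2)[C@H]1O[Si](C)(C)C(C)(C)C
A1 | alternative 1 | furanone-linked C6 aldehyde with (Z)-2-(bromomethyl)enoate at C7 (C5 and C9 silyl ethers, C8 p-methoxybenzyl ether) | O=C[C@@H](O[Si](C)(C)C(C)(C)C)[C@@H](C)C1=CC(=O)[C@@](C)(O1)[C@@H](O[Si](C)(C)C(C)(C)C)[C@@H](OCc1ccc(OC)cc1)/C=C(\CBr)C(=O)OC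
A2 | alternative 2 | 1-(ethoxyethynyl)-2-[(E)-prop-1-enyl]cyclohexanol with C7 isopropenyl, O8/O9 acetonide and C10 triethylsilyl ether | CCOC#C[C@]1(O)[C@@H](/C=C/C)[C@H](C(C)=C)[C@@H]2OC(C)(C)O[C@@H]2[C@]1(C)O[Si](CC)(CC)CC
A3 | alternative 3 | cyclodec-2-ynone with trans lactone, C8 angelate, C10–OH free | C/C=C(/C)C(=O)O[C@H]1[C@@H]2[C@H](OC(=O)C2=C)[C@@H](O[Si](C)(C)C(C)(C)C)[C@@H](C)C#CC(=O)[C@@](C)(O)[C@H]1O[Si](C)(C)C(C)(C)C
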